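With the butenolide atoms labelled O1, C2 (C=O), C3 (OMe), C4 and C5, the plan rests on one structural fact: ring A on C4 and the ring oxygen O1 on C5 are neighbours, the pattern produced when an aryl group and a carboxylate oxygen trade places across a C–C bond. One MgBr2-promoted dyotropic ring expansion of a β-lactone therefore forms C4–ring A and C5–O1, creates the five-membered lactone and hands the auxiliary-set configuration on to C5. The precursor is a 3-methoxyoxetan-2-one whose C4 carries a (1R)-1-(4-silyloxyphenyl)-2-(ring B)ethyl group; its ring epimers are used together, because C3 and C4 later become sp2.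

Key step: step 12

Remark on the chemistry: TBS = tert-butyldimethylsilyl and prenyl = 3-methylbut-2-en-1-yl. The C3 and C4 centres of lactones 21 and 22 are carried as epimer mixtures on purpose, since only the aryl-bearing carbon (later C5) has to be stereodefined.

Step 1
Reactants: 1 4-hydroxybenzaldehyde; 2 prenyl bromide (1-bromo-3-methylbut-2-ene)
Product: 3 4-hydroxy-3-prenylbenzaldehyde
Conditions: KOH, H2O, rt
Reagents that add atoms: none
Why: Direct C-alkylation of a phenoxide: in water the hydrogen-bonded phenoxide oxygen is shielded, so part of the allylic bromide is attacked through the ortho carbon (both ortho positions are equivalent), and the C-prenylated phenol should be separable from the O-prenyl ether by chromatography.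

Step 2
Reactants: 3 4-hydroxy-3-prenylbenzaldehyde
Product: 4 4-(TBSO)-3-prenylbenzaldehyde
Conditions: TBSCl, imidazole, DMF, rt
Reagents that add atoms: tert-butyldimethylsilyl chloride, CC(C)(C)[Si](C)(C)Cl
Why: Standard imidazole-mediated silylation of a phenol, to which aldehyde and alkene are inert.

Step 3
Reactants: 4 4-(TBSO)-3-prenylbenzaldehyde
Product: 5 [4-(TBSO)-3-prenylphenyl]methanol
Conditions: NaBH4, MeOH, 0 °C
Reagents that add atoms: none
Why: Borohydride reduction of an aryl aldehyde, run briefly at 0 °C so that the aryl silyl ether and the alkene stay untouched.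

Step 4
Reactants: 5 [4-(TBSO)-3-prenylphenyl]methanol
Product: 6 4-(bromomethyl)-2-prenylphenyl TBS ether
Conditions: CBr4, PPh3, CH2Cl2, 0 °C
Reagents that add atoms: carbon tetrabromide, BrC(Br)(Br)Br
Why: Appel bromination: bromide displaces the alkoxyphosphonium ion under neutral conditions, so no HBr is present to add to the prenyl alkene or cleave the silyl ether, and the reactive benzylic bromide is passed through a short plug and used at once.

Step 5
Reactants: 7 methoxyacetyl chloride
Product: 8 S-phenyl 2-methoxyethanethioate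
Conditions: PhSH, pyridine, CH2Cl2, 0 °C
Reagents that add atoms: thiophenol, Sc1ccccc1
Why: Acylation of a thiol by an acid chloride (thioester formation), which provides the C2–C3 unit as an enolisable acyl donor with a good leaving group.

Step 6
Reactants: 9 4-hydroxyphenylacetic acid
Product: 11 2-[4-(TBSO)phenyl]acetic acid, via silyl ester 10 (not isolated)
Conditions: TBSCl (2.3 equiv), imidazole, DMF, rt; then AcOH, THF/H2O, rt
Reagents that add atoms: tert-butyldimethylsilyl chloride, CC(C)(C)[Si](C)(C)Cl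
Why: Exhaustive silylation followed by selective hydrolysis of the silyl ester, which is far more labile than the aryl silyl ether in mildly acidic aqueous medium.

Step 7
Reactants: 11 2-[4-(TBSO)phenyl]acetic acid; 12 (R)-4-benzyl-2-oxazolidinone
Product: 14 (R)-4-benzyl-3-{2-[4-(TBSO)phenyl]acetyl}oxazolidin-2-one, via mixed pivalic anhydride 13 (not isolated)
Conditions: t-BuCOCl, Et3N, THF, −20 °C; then 12, LiCl, −20 °C to rt
Reagents that add atoms: none
Why: N-Acylation of the oxazolidinone through a mixed pivalic anhydride (Et3N/LiCl protocol), in which the hindered pivaloyl carbonyl is not attacked and the arylacetyl group is transferred.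

Step 8
Reactants: 14 (R)-4-benzyl-3-{2-[4-(TBSO)phenyl]acetyl}oxazolidin-2-one; 6 4-(bromomethyl)-2-prenylphenyl TBS ether
Product: 16 (R)-4-benzyl-3-{(2R)-2-[4-(TBSO)phenyl]-3-[4-(TBSO)-3-prenylphenyl]propanoyl}oxazolidin-2-one, via sodium Z-enolate 15 (not isolated)
Conditions: NaN(SiMe3)2 (1.05 equiv), THF, −78 °C; then 6 (1.3 equiv), −78 to −40 °C
Reagents that add atoms: none
Why: Evans asymmetric alkylation: the chelated sodium Z-enolate is shielded on one face by the benzyl group of the (R)-auxiliary, so the benzylic bromide enters from the other face and sets the (2R) centre (R here because ring A outranks the new benzylic carbon).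

Step 9
Reactants: 16 (R)-4-benzyl-3-{(2R)-2-[4-(TBSO)phenyl]-3-[4-(TBSO)-3-prenylphenyl]propanoyl}oxazolidin-2-one
Product: 17 (2R)-2-[4-(TBSO)phenyl]-3-[4-(TBSO)-3-prenylphenyl]propan-1-ol
Conditions: LiBH4, H2O (1 equiv), Et2O, 0 °C
Reagents that add atoms: none
Why: Reductive removal of the auxiliary with LiBH4: hydride attacks the exocyclic imide carbonyl, the α-centre is not enolised, and the oxazolidinone is recovered.

Step 10
Reactants: 17 (2R)-2-[4-(TBSO)phenyl]-3-[4-(TBSO)-3-prenylphenyl]propan-1-ol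
Product: 18 (2R)-2-[4-(TBSO)phenyl]-3-[4-(TBSO)-3-prenylphenyl]propanal
Conditions: Dess–Martin periodinane, CH2Cl2, 0 °C to rt; crude aldehyde used at once
Reagents that add atoms: none
Why: Dess–Martin oxidation, an amine-free oxidation suited to epimerisable α-aryl aldehydes, with the crude aldehyde carried on the same day without chromatography.

Step 11
Reactants: 18 (2R)-2-[4-(TBSO)phenyl]-3-[4-(TBSO)-3-prenylphenyl]propanal; 8 S-phenyl 2-methoxyethanethioate
Product: 21 3-methoxy-4-{(1R)-1-[4-(TBSO)phenyl]-2-[4-(TBSO)-3-prenylphenyl]ethyl}oxetan-2-one as a mixture of ring epimers, via lithium thioester enolate 19 (not isolated), via lithium aldolate 20 (not isolated)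
Conditions: 8 (1.3 equiv), LiN(iPr)2 (1.2 equiv), THF, −78 °C; then 18, −78 °C; warm to 0 °C
Reagents that add atoms: none
Why: Thiol ester enolate aldol addition followed by spontaneous lactonisation: the aldehyde is consumed at −78 °C with no free amide base present, the lithium aldolate then attacks the thioester carbonyl (4-exo-trig) and expels thiophenolate on warming, the aryl-bearing centre is untouched and the two new ring centres are deliberately left uncontrolled.

Step 12
Reactants: 21 3-methoxy-4-{(1R)-1-[4-(TBSO)phenyl]-2-[4-(TBSO)-3-prenylphenyl]ethyl}oxetan-2-one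
Product: 22 (5R)-3-methoxy-4-[4-(TBSO)phenyl]-5-[4-(TBSO)-3-prenylbenzyl]dihydrofuran-2(3H)-one as a mixture of C3 and C4 epimers
Conditions: MgBr2·OEt2 (1.5 equiv), CH2Cl2, 0 °C to rt
Reagents that add atoms: none
Why: MgBr2 binds the lactone carbonyl (and the neighbouring methoxy oxygen) and weakens the ring C4–O bond; ring A, turned antiperiplanar to that bond by rotation about the exocyclic C–C bond, bridges as a phenonium ion and ends on the former oxetanone C4, while the carboxylate oxygen bonds to the carbon that ring A leaves, so the two groups exchange places with release of four-ring strain. The closest known reaction type is the MgBr2-promoted dyotropic (Wagner–Meerwein type) rearrangement of 4-(1-substituted alkyl)oxetan-2-ones to γ-butyrolactones. The five-membered lactone closes by ring expansion, formally a 5-exo-tet opening of the three-membered phenonium ring by the carboxylate oxygen. The C5 stereocentre is set by substrate control: oxygen enters anti to the departing aryl group, the carbon is inverted, and with the changed substituent ranking the (1R) side-chain centre should become (5R) for every ring epimer of 21. The step needs migration of ring A in preference to the hydrogen or the benzyl carbon and no free cation at C5; the para-silyloxy group makes ring A the best bridging group, and a mild Lewis acid in a non-ionising solvent should keep the shift concerted and leave the silyl ethers and the prenyl alkene alone.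

Step 13
Reactants: 22 (5R)-3-methoxy-4-[4-(TBSO)phenyl]-5-[4-(TBSO)-3-prenylbenzyl]dihydrofuran-2(3H)-one
Product: 26 (5R)-3-methoxy-4-[4-(TBSO)phenyl]-5-[4-(TBSO)-3-prenylbenzyl]furan-2(5H)-one, via lithium lactone enolate 23 (not isolated), via selenide 24 (not isolated), via selenoxide 25 (not isolated)
Conditions: LiN(iPr)2, THF, −78 °C; PhSeBr, −78 °C; then pyridine, 30% H2O2, CH2Cl2, 0 °C
Reagents that add atoms: none
Why: α-Selenenylation and selenoxide syn-elimination: the C3 enolate takes selenium on the face anti to the C4 aryl group, hence syn to C4–H, and the selenoxide eliminates toward that only β-hydrogen to give the conjugated C3=C4 alkene, while pyridine and excess H2O2 remove benzeneselenenic acid before it can add to the prenyl alkene, and C5 is not touched.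

Step 14
Reactants: 26 (5R)-3-methoxy-4-[4-(TBSO)phenyl]-5-[4-(TBSO)-3-prenylbenzyl]furan-2(5H)-one
Product: 27 (5R)-5-[4-hydroxy-3-(3-methylbut-2-en-1-yl)benzyl]-4-(4-hydroxyphenyl)-3-methoxyfuran-2(5H)-one
Conditions: Bu4NF, AcOH (1:1), THF, 0 °C
Reagents that add atoms: none
Why: Fluoride cleavage of aryl silyl ethers, buffered with acetic acid so that the medium never becomes basic enough to deprotonate C5–H of the butenolide and racemise C5.

Compound list

1 | 4-hydroxybenzaldehyde | O=Cc1ccc(O)cc1 | starting material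
2 | prenyl bromide (1-bromo-3-methylbut-2-ene) | CC(C)=CCBr | starting material
3 | 4-hydroxy-3-(3-methylbut-2-en-1-yl)benzaldehyde | O=Cc1ccc(O)c(CC=C(C)C)c1 | intermediate
4 | 4-(tert-butyldimethylsilyloxy)-3-(3-methylbut-2-en-1-yl)benzaldehyde | O=Cc1ccc(O[Si](C)(C)C(C)(C)C)c(CC=C(C)C)c1 | intermediate
5 | [4-(tert-butyldimethylsilyloxy)-3-(3-methylbut-2-en-1-yl)phenyl]methanol | OCc1ccc(O[Si](C)(C)C(C)(C)C)c(CC=C(C)C)c1 | intermediate
6 | [4-(bromomethyl)-2-(3-methylbut-2-en-1-yl)phenoxy](tert-butyl)dimethylsilane | BrCc1ccc(O[Si](C)(C)C(C)(C)C)c(CC=C(C)C)c1 | intermediate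
7 | methoxyacetyl chloride | COCC(=O)Cl | starting material
8 | S-phenyl 2-methoxyethanethioate | COCC(=O)Sc1ccccc1 | intermediate
9 | 4-hydroxyphenylacetic acid | O=C(O)Cc1ccc(O)cc1 | starting material
10 | tert-butyldimethylsilyl 2-[4-(tert-butyldimethylsilyloxy)phenyl]acetate | CC(C)(C)[Si](C)(C)OC(=O)Cc1ccc(O[Si](C)(C)C(C)(C)C)cc1 | intermediate
11 | 2-[4-(tert-butyldimethylsilyloxy)phenyl]acetic acid | O=C(O)Cc1ccc(O[Si](C)(C)C(C)(C)C)cc1 | intermediate
12 | (R)-4-benzyl-2-oxazolidinone | O=C1N[C@H](Cc2ccccc2)CO1 | starting material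
13 | 2-[4-(tert-butyldimethylsilyloxy)phenyl]acetic pivalic anhydride | CC(C)(C)C(=O)OC(=O)Cc1ccc(O[Si](C)(C)C(C)(C)C)cc1 | intermediate
14 | (R)-4-benzyl-3-{2-[4-(tert-butyldimethylsilyloxy)phenyl]acetyl}oxazolidin-2-one | O=C(Cc1ccc(O[Si](C)(C)C(C)(C)C)cc1)N1[C@H](Cc2ccccc2)COC1=O | intermediate
15 | sodium (Z)-enolate of 14 (oxygen and ring A cis) | [Na+].[O-]/C(=C\c1ccc(O[Si](C)(C)C(C)(C)C)cc1)N1[C@H](Cc2ccccc2)COC1=O | intermediate
16 | (R)-4-benzyl-3-{(2R)-2-[4-(TBSO)phenyl]-3-[4-(TBSO)-3-prenylphenyl]propanoyl}oxazolidin-2-one | O=C([C@H](Cc1ccc(O[Si](C)(C)C(C)(C)C)c(CC=C(C)C)c1)c1ccc(O[Si](C)(C)C(C)(C)C)cc1)N1[C@H](Cc2ccccc2)COC1=O | intermediate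
17 | (2R)-2-[4-(TBSO)phenyl]-3-[4-(TBSO)-3-prenylphenyl]propan-1-ol | OC[C@H](Cc1ccc(O[Si](C)(C)C(C)(C)C)c(CC=C(C)C)c1)c1ccc(O[Si](C)(C)C(C)(C)C)cc1 | intermediate
18 | (2R)-2-[4-(TBSO)phenyl]-3-[4-(TBSO)-3-prenylphenyl]propanal | O=C[C@H](Cc1ccc(O[Si](C)(C)C(C)(C)C)c(CC=C(C)C)c1)c1ccc(O[Si](C)(C)C(C)(C)C)cc1 | intermediate
19 | lithium enolate of thioester 8 | [Li+].[O-]C(=COC)Sc1ccccc1 | intermediate
20 | lithium alkoxide of S-phenyl (4R)-3-hydroxy-2-methoxy-4-[4-(TBSO)phenyl]-5-[4-(TBSO)-3-prenylphenyl]pentanethioate (C2 and C3 epimers) | [Li+].COC(C(=O)Sc1ccccc1)C([O-])[C@H](Cc1ccc(O[Si](C)(C)C(C)(C)C)c(CC=C(C)C)c1)c1ccc(O[Si](C)(C)C(C)(C)C)cc1 | intermediate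
21 | 3-methoxy-4-{(1R)-1-[4-(TBSO)phenyl]-2-[4-(TBSO)-3-prenylphenyl]ethyl}oxetan-2-one (mixture of ring epimers) | COC1C(=O)OC1[C@H](Cc1ccc(O[Si](C)(C)C(C)(C)C)c(CC=C(C)C)c1)c1ccc(O[Si](C)(C)C(C)(C)C)cc1 | intermediate
22 | (5R)-3-methoxy-4-[4-(TBSO)phenyl]-5-[4-(TBSO)-3-prenylbenzyl]dihydrofuran-2(3H)-one (C3 and C4 epimers) | COC1C(c2ccc(O[Si](C)(C)C(C)(C)C)cc2)[C@@H](Cc2ccc(O[Si](C)(C)C(C)(C)C)c(CC=C(C)C)c2)OC1=O | intermediate
23 | lithium enolate of lactone 22 (5R; C4 epimers) | [Li+].COC1=C([O-])O[C@H](Cc2ccc(O[Si](C)(C)C(C)(C)C)c(CC=C(C)C)c2)C1c1ccc(O[Si](C)(C)C(C)(C)C)cc1 | intermediate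
24 | (5R)-3-methoxy-3-(phenylselanyl)-4-[4-(TBSO)phenyl]-5-[4-(TBSO)-3-prenylbenzyl]dihydrofuran-2(3H)-one (selenium trans to the C4 aryl group) | COC1([Se]c2ccccc2)C(c2ccc(O[Si](C)(C)C(C)(C)C)cc2)[C@@H](Cc2ccc(O[Si](C)(C)C(C)(C)C)c(CC=C(C)C)c2)OC1=O | intermediate
25 | selenoxide of 24 | COC1([Se](=O)c2ccccc2)C(c2ccc(O[Si](C)(C)C(C)(C)C)cc2)[C@@H](Cc2ccc(O[Si](C)(C)C(C)(C)C)c(CC=C(C)C)c2)OC1=O | intermediate
26 | (5R)-3-methoxy-4-[4-(TBSO)phenyl]-5-[4-(TBSO)-3-prenylbenzyl]furan-2(5H)-one | COC1=C(c2ccc(O[Si](C)(C)C(C)(C)C)cc2)[C@@H](Cc2ccc(O[Si](C)(C)C(C)(C)C)c(CC=C(C)C)c2)OC1=O | intermediate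
27 | (5R)-5-[4-hydroxy-3-(3-methylbut-2-en-1-yl)benzyl]-4-(4-hydroxyphenyl)-3-methoxyfuran-2(5H)-one | COC1=C(c2ccc(O)cc2)[C@@H](Cc2ccc(O)c(CC=C(C)C)c2)OC1=O | target

Total step count: 14 steps.
Longest linear sequence: 11 steps (steps 1–4, then 8–14, from 4-hydroxybenzaldehyde).

Steps most likely to fail

1. Step 12. The hydrogen on the aryl-bearing carbon may migrate instead of ring A, the phenonium ion may open to a free cation so that configuration is lost, or the β-lactone may eliminate with loss of CO2. The fallback makes the C4–ring A bond by cross-coupling and the stereocentre by glycolate alkylation; it sets out from bromide 6 and returns at butenolide 26.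
   - The sodium enolate (NaN(SiMe3)2, THF, −78 °C) of (S)-4-benzyl-3-[2-(4-methoxybenzyloxy)acetyl]oxazolidin-2-one F1 (from (S)-4-benzyl-2-oxazolidinone, n-BuLi and (4-methoxybenzyloxy)acetyl chloride) would be alkylated with 6 to give the (2R)-imide F2 (Evans-type glycolate alkylation).
   - MeOMgBr in MeOH/CH2Cl2 at 0 °C should give the methyl ester F3.
   - DDQ in CH2Cl2/pH 7 buffer should remove the 4-methoxybenzyl group and give the hydroxy ester F4.
   - Acylation with methoxyacetyl chloride 7 and pyridine gives the diester F5.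
   - Dieckmann cyclisation with LiN(SiMe3)2 at −78 °C should give the 3-methoxytetronic acid F6.
   - Tf2O and iPr2NEt at −78 °C give the enol triflate F7.
   - Suzuki–Miyaura coupling with 4-(tert-butyldimethylsilyloxy)phenylboronic acid (Pd(PPh3)4, K3PO4, THF/H2O, 40 °C) returns to the route at 26.

2. Step 11. The lithium enolate may deprotonate the α-aryl aldehyde and erode the aryl-bearing centre, the aldolate may revert on warming, or thiophenolate may open the lactone. The fallback builds the β-lactone with no base in contact with the aldehyde; it sets out from aldehyde 18 and returns at β-lactone 21.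
   - A Mukaiyama aldol addition of 2-methoxy-1,1-bis(trimethylsilyloxy)ethene (BF3·OEt2, CH2Cl2, −78 °C; the silyl ester is cleaved on aqueous work-up) should give the β-hydroxy acid F8.
   - Carboxyl activation with PhSO2Cl in pyridine at 0 °C should close the four-membered ring with retention at the carbinol carbon and give 21.

3. Step 13. The selenium electrophile or benzeneselenenic acid may add to the prenyl alkene, the peroxide may epoxidise it, or selenium may enter syn to the C4 aryl group so that no syn hydrogen is available. The fallback introduces the double bond by palladium chemistry without selenium or peroxide; it sets out from lactone 22 and returns at butenolide 26.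
   - LiN(iPr)2 and Me3SiCl at −78 °C should give the trimethylsilyl ketene acetal F9.
   - Dehydrogenation with catalytic Pd(OAc)2 and allyl methyl carbonate in MeCN at reflux (Tsuji-type dehydrosilylation, a catalytic variant of the Saegusa–Ito oxidation) should give 26.

Further compounds

F1 | step 12 | (S)-4-benzyl-3-[2-(4-methoxybenzyloxy)acetyl]oxazolidin-2-one | COc1ccc(COCC(=O)N2[C@@H](Cc3ccccc3)COC2=O)cc1
F2 | step 12 | (S)-4-benzyl-3-{(2R)-2-(4-methoxybenzyloxy)-3-[4-(TBSO)-3-prenylphenyl]propanoyl}oxazolidin-2-one | O=C([C@@H](Cc1ccc(O[Si](C)(C)C(C)(C)C)c(CC=C(C)C)c1)OCc1ccc(OC)cc1)N1[C@@H](Cc2ccccc2)COC1=O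
F3 | step 12 | methyl (2R)-2-(4-methoxybenzyloxy)-3-[4-(TBSO)-3-prenylphenyl]propanoate | COC(=O)[C@@H](Cc1ccc(O[Si](C)(C)C(C)(C)C)c(CC=C(C)C)c1)OCc1ccc(OC)cc1
F4 | step 12 | methyl (2R)-2-hydroxy-3-[4-(TBSO)-3-prenylphenyl]propanoate | COC(=O)[C@@H](Cc1ccc(O[Si](C)(C)C(C)(C)C)c(CC=C(C)C)c1)O
F5 | step 12 | methyl (2R)-2-(2-methoxyacetoxy)-3-[4-(TBSO)-3-prenylphenyl]propanoate | COC(=O)[C@@H](Cc1ccc(O[Si](C)(C)C(C)(C)C)c(CC=C(C)C)c1)OC(=O)COC
F6 | step 12 | (5R)-4-hydroxy-3-methoxy-5-[4-(TBSO)-3-prenylbenzyl]furan-2(5H)-one | COC1=C(O)[C@@H](Cc2ccc(O[Si](C)(C)C(C)(C)C)c(CC=C(C)C)c2)OC1=O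
F7 | step 12 | (5R)-3-methoxy-5-[4-(TBSO)-3-prenylbenzyl]-4-(trifluoromethylsulfonyloxy)furan-2(5H)-one | COC1=C(OS(=O)(=O)C(F)(F)F)[C@@H](Cc2ccc(O[Si](C)(C)C(C)(C)C)c(CC=C(C)C)c2)OC1=O
F8 | step 11 | (4R)-3-hydroxy-2-methoxy-4-[4-(TBSO)phenyl]-5-[4-(TBSO)-3-prenylphenyl]pentanoic acid (C2 and C3 epimers) | COC(C(=O)O)C(O)[C@H](Cc1ccc(O[Si](C)(C)C(C)(C)C)c(CC=C(C)C)c1)c1ccc(O[Si](C)(C)C(C)(C)C)cc1
F9 | step 13 | trimethylsilyl ketene acetal of lactone 22 (5R; C4 epimers) | COC1=C(O[Si](C)(C)C)O[C@H](Cc2ccc(O[Si](C)(C)C(C)(C)C)c(CC=C(C)C)c2)C1c1ccc(O[Si](C)(C)C(C)(C)C)cc1
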